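Starting material that leaves a closed flask stands as target, apart from what sits on the catalyst, and in the dawn run the catalyst is charged at 0.5 mol%. So one measure serves for the rate: the dose D, the natural logarithm of charged over remaining starting material. Its slope is the flask's pseudo-first-order constant.

| flask | starting material | free catalyst | remark | time |
|---|---|---|---|---|
| dawn | 0.81 M | 0.5 mol% | run made earlier |  |
| south | 0.74 M | 0.8 mol% |  | 2.5 min |
| north-west | 0.74 M | 0.5 mol% |  | 2.5 min |
| west | 0.74 M | 0.25 mol% |  | 2.5 min |
| south-west | 3.0 M | 0.5 mol% |  | 2.5 min |
| east | 0.50 M | 0.15 mol% |  | 2.5 min |

- dawn (time / s: target / %): 10.0: 12.6; 12.0: 14.0; 15.0: 16.8; 25.0: 22.6; 40.0: 26.5; 60.0: 29.1; 90.0: 30.5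

(scatter of a reading: 0.3 percentage points)

- the analysis behind the earlier runs scatters by 0.3 percentage points, standard deviation
- no earlier run changes the charge of free catalyst; that part of a forecast is a guess

- all flasks from highest to lowest amount of target, in percent of the starting material charged, at 2.5 min (south / north-west / west / south-west / east)
- the same order at 10 min (south / north-west / west / south-west / east)
- the amount of target, in percent of the starting material charged of the flask you put first, at 2.5 min
- the amount of target, in percent of the starting material charged of the flask you put last, at 2.5 min

In the dawn run D gains 0.173 from 10.0 s to 40.0 s, but 0.0199 from 60.0 s to 90.0 s. These are readings, and the late gain, being smaller, feels the scatter more. The slope has fallen by a factor 8.68, more than the factor 1.44 by which the starting material has shrunk at the last reading, and D has already taken that shrinking out. I read the fall as catalyst dying at a constant k of 0.0432 s⁻¹.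

The dose at the last reading, 0.364, plus a tail of 0.00750 gives a final dose L of 0.371, and the slope at the start was L·k, or 0.0160 s⁻¹.

Dividing L by the molar catalyst charge c, here 4.05 mM, gives Λ, the catalyst's reach, the final dose per molar catalyst charged: 91.7 M⁻¹. No earlier run varies the catalyst, so carrying Λ across flasks is a guess. On that k, hardly any of the dose remains unspent by 2.5 min, a share of 0.153%, so my order follows c at both times. My reckoning gives south-west 74.7% and east 6.65%.

The forecast, holding that “L scales with absolute catalyst concentration”, gives south-west > south > north-west > west > east at 2.5 min and south-west > south > north-west > west > east at 10 min, with south-west at 74% (42% to 82%) and east at 6.6% (5% to 10%) at 2.5 min.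

The flasks give south-west > south > north-west > west > east at 2.5 min and south-west > south > north-west > west > east at 10 min, with south-west at 74.0% and east at 6.53% at 2.5 min.

starting material + free catalyst ⇌ catalyst intermediate A (K = 0.845 M⁻¹, k = 17.5 M⁻¹ s⁻¹); catalyst intermediate B → free catalyst + target (k = 13.8 s⁻¹); free catalyst → spent catalyst (k = 0.0786 s⁻¹); catalyst intermediate A ⇌ catalyst intermediate B (K = 28.9, k = 14.6 s⁻¹) In south-west at 2.50 min, spent catalyst is 99.7% of the catalyst charged, and 26% of the starting material is left. Take a neighbour flask with east's loading and 0.85 M of starting material: c is 1.28 mM, so Λ gives a dose of 0.117 and target of 11.0%. That neighbour stands at 10.8% at 2.50 min, with 89% of its starting material left.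

(The runs stem from a simulated flask on assumed constants; the scatter is artificial.)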